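Assumption: the target has no stereocentre and its side-chain alkene carries two identical methyl groups, so the SMILES defines one achiral compound and there is no enantiomer or alkene geometry to control.

**Retrosynthetic overview**
1. The prenyl group comes from an allyl group by a final cross-metathesis with 2-methyl-2-butene; the two phenols are carried as MOM ethers.
2. The C2–OAr bond comes from addition–elimination of 4-(methoxymethoxy)phenoxide on a 2-(methylsulfonyl)chromone.
3. Key C–C bond (C2–C3): Claisen-type condensation of an acetophenone enolate with CS2. The pyranone ring (ring C) closes in the same flask and is the only ring built; ring A and the hydroquinone ring are bought.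
4. The C8 allyl comes from an aromatic Claisen rearrangement of a 2-O-allyl-6-O-MOM acetophenone, which also leaves only one free ortho-OH and so fixes 8- over 6-substitution.

**Route**

Step 1
Reactants: 1 1-(2,6-dihydroxy-4-methoxyphenyl)ethanone
Product: 2 1-[2-hydroxy-4-methoxy-6-(methoxymethoxy)phenyl]ethanone
Conditions: MOMCl (1.15 equiv), i-Pr2NEt (1.5 equiv), CH2Cl2, 0 °C → rt
Reagents that add atoms: chloromethyl methyl ether (MOMCl), COCCl
Why: Williamson-type MOM protection stops after one phenol, because the remaining OH is locked in a strong hydrogen bond to the ketone and is not alkylated with an amine base.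

Step 2
Reactants: 2 1-[2-hydroxy-4-methoxy-6-(methoxymethoxy)phenyl]ethanone; 3 allyl bromide
Product: 4 1-[2-(allyloxy)-4-methoxy-6-(methoxymethoxy)phenyl]ethanone
Conditions: K2CO3 (2 equiv), DMF, 60 °C
Reagents that add atoms: none
Why: Williamson ether synthesis under K2CO3/DMF alkylates the chelated phenol on oxygen.

Step 3
Reactants: 4 1-[2-(allyloxy)-4-methoxy-6-(methoxymethoxy)phenyl]ethanone
Product: 6 1-[3-allyl-2-hydroxy-4-methoxy-6-(methoxymethoxy)phenyl]ethanone, via ortho-dienone 5 (not isolated)
Conditions: PhNEt2, 200 °C, Ar, sealed tube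
Reagents that add atoms: none
Why: Aromatic Claisen rearrangement ([3,3]-sigmatropic shift) delivers the allyl group to the only free ortho position, and tautomerisation of the transient racemic dienone leaves the phenol next to the allyl group as the only free OH.

Step 4
Reactants: 6 1-[3-allyl-2-hydroxy-4-methoxy-6-(methoxymethoxy)phenyl]ethanone; 7 carbon disulfide
Product: 9 8-allyl-4-hydroxy-7-methoxy-5-(methoxymethoxy)-2H-chromene-2-thione, via β-keto dithioate 8 (not isolated)
Conditions: KOt-Bu (3.5 equiv), CS2 (3 equiv), THF, 0 °C → rt; then cold 1 M HCl to pH 3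
Reagents that add atoms: none
Why: Claisen-type condensation in which the ketone enolate is C-thioacylated by CS2 to form the C2–C3 bond, after which the neighbouring phenoxide closes the pyranone ring by addition–elimination at the dithiocarboxylate with loss of H2S.

Step 5
Reactants: 9 8-allyl-4-hydroxy-7-methoxy-5-(methoxymethoxy)-2H-chromene-2-thione
Product: 10 8-allyl-7-methoxy-5-(methoxymethoxy)-2-(methylsulfanyl)-4H-chromen-4-one
Conditions: MeI (1.2 equiv), K2CO3 (1.5 equiv), acetone, rt
Reagents that add atoms: iodomethane (MeI), CI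
Why: SN2 S-alkylation of the soft, acidic mercapto/thioxo tautomer gives the 2-(methylsulfanyl)chromone.

Step 6
Reactants: 10 8-allyl-7-methoxy-5-(methoxymethoxy)-2-(methylsulfanyl)-4H-chromen-4-one
Product: 12 8-allyl-7-methoxy-5-(methoxymethoxy)-2-(methylsulfonyl)-4H-chromen-4-one, via sulfoxide 11 (not isolated)
Conditions: mCPBA (2.2 equiv), CH2Cl2, 0 °C → rt
Reagents that add atoms: 3-chloroperoxybenzoic acid (mCPBA), OOC(=O)c1cccc(Cl)c1
Why: Peracid sulfide oxidation proceeds through the sulfoxide to the sulfone faster than the monosubstituted allyl alkene is epoxidised when the peracid is limited to 2.2 equiv at 0 °C to rt.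

Step 7
Reactants: 13 4-(benzyloxy)phenol
Product: 14 1-(benzyloxy)-4-(methoxymethoxy)benzene
Conditions: NaH (1.2 equiv), DMF, 0 °C; MOMCl (1.2 equiv), 0 °C → rt
Reagents that add atoms: chloromethyl methyl ether (MOMCl), COCCl
Why: Williamson-type MOM protection of the sodium phenoxide.

Step 8
Reactants: 14 1-(benzyloxy)-4-(methoxymethoxy)benzene
Product: 15 4-(methoxymethoxy)phenol
Conditions: H2 (1 atm), 10% Pd/C, EtOAc, rt
Reagents that add atoms: none
Why: Catalytic hydrogenolysis cleaves the benzyl ether while the MOM acetal is inert, and this fragment carries no alkene.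

Step 9
Reactants: 12 8-allyl-7-methoxy-5-(methoxymethoxy)-2-(methylsulfonyl)-4H-chromen-4-one; 15 4-(methoxymethoxy)phenol
Product: 16 8-allyl-7-methoxy-5-(methoxymethoxy)-2-[4-(methoxymethoxy)phenoxy]-4H-chromen-4-one
Conditions: 15 (1.2 equiv), K2CO3 (1.5 equiv), DMF, rt
Reagents that add atoms: none
Why: Addition–elimination (vinylogous SNAr-type substitution) of the phenoxide at the electrophilic C2 of the chromone expels methanesulfinate.

Step 10
Reactants: 16 8-allyl-7-methoxy-5-(methoxymethoxy)-2-[4-(methoxymethoxy)phenoxy]-4H-chromen-4-one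
Product: 18 8-allyl-5-hydroxy-2-(4-hydroxyphenoxy)-7-methoxy-4H-chromen-4-one, via mono-MOM ether 17 (not isolated)
Conditions: 3 M aq HCl, MeOH/THF (1:1), rt → 40 °C, monitored by TLC
Reagents that add atoms: none
Why: Acid-catalysed MOM acetal cleavage with methanol as the trap removes the chelation-activated 5-O-MOM first and then the 4'-O-MOM, while the allyl group and the 7-OMe are inert.

Step 11
Reactants: 18 8-allyl-5-hydroxy-2-(4-hydroxyphenoxy)-7-methoxy-4H-chromen-4-one; 19 2-methyl-2-butene
Product: 20 7-O-methylepimedonin G, 5-hydroxy-2-(4-hydroxyphenoxy)-7-methoxy-8-(3-methylbut-2-en-1-yl)-4H-chromen-4-one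
Conditions: second-generation Grubbs catalyst (H2IMes)(PCy3)Cl2Ru=CHPh (5 mol%), 19/CH2Cl2 (1:2), 40 °C, sealed tube
Reagents that add atoms: none
Why: Olefin cross-metathesis of the terminal allyl alkene with a large excess of 2-methyl-2-butene converts allyl into prenyl with loss of propene, and the product alkene has two identical methyl groups so no geometry has to be set.

**Compound list**
1 | 1-(2,6-dihydroxy-4-methoxyphenyl)ethanone (2',6'-dihydroxy-4'-methoxyacetophenone) | CC(=O)c1c(O)cc(OC)cc1O | starting material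
2 | 1-[2-hydroxy-4-methoxy-6-(methoxymethoxy)phenyl]ethanone | CC(=O)c1c(O)cc(OC)cc1OCOC | intermediate
3 | allyl bromide (3-bromoprop-1-ene) | C=CCBr | starting material
4 | 1-[2-(allyloxy)-4-methoxy-6-(methoxymethoxy)phenyl]ethanone | CC(=O)c1c(OCC=C)cc(OC)cc1OCOC | intermediate
5 | 2-acetyl-6-allyl-5-methoxy-3-(methoxymethoxy)cyclohexa-2,4-dien-1-one (transient ortho-dienone, racemic) | CC(=O)C1=C(OCOC)C=C(OC)C(CC=C)C1=O | intermediate
6 | 1-[3-allyl-2-hydroxy-4-methoxy-6-(methoxymethoxy)phenyl]ethanone | CC(=O)c1c(O)c(CC=C)c(OC)cc1OCOC | intermediate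
7 | carbon disulfide | S=C=S | starting material
8 | 3-[3-allyl-2-hydroxy-4-methoxy-6-(methoxymethoxy)phenyl]-3-oxopropanedithioic acid (potassium salt in the flask) | SC(=S)CC(=O)c1c(O)c(CC=C)c(OC)cc1OCOC | intermediate
9 | 8-allyl-4-hydroxy-7-methoxy-5-(methoxymethoxy)-2H-chromene-2-thione | S=c1cc(O)c2c(OCOC)cc(OC)c(CC=C)c2o1 | intermediate
10 | 8-allyl-7-methoxy-5-(methoxymethoxy)-2-(methylsulfanyl)-4H-chromen-4-one | CSc1cc(=O)c2c(OCOC)cc(OC)c(CC=C)c2o1 | intermediate
11 | 8-allyl-7-methoxy-5-(methoxymethoxy)-2-(methylsulfinyl)-4H-chromen-4-one (racemic at sulfur) | CS(=O)c1cc(=O)c2c(OCOC)cc(OC)c(CC=C)c2o1 | intermediate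
12 | 8-allyl-7-methoxy-5-(methoxymethoxy)-2-(methylsulfonyl)-4H-chromen-4-one | CS(=O)(=O)c1cc(=O)c2c(OCOC)cc(OC)c(CC=C)c2o1 | intermediate
13 | 4-(benzyloxy)phenol | Oc1ccc(OCc2ccccc2)cc1 | starting material
14 | 1-(benzyloxy)-4-(methoxymethoxy)benzene | COCOc1ccc(OCc2ccccc2)cc1 | intermediate
15 | 4-(methoxymethoxy)phenol | COCOc1ccc(O)cc1 | intermediate
16 | 8-allyl-7-methoxy-5-(methoxymethoxy)-2-[4-(methoxymethoxy)phenoxy]-4H-chromen-4-one | COCOc1ccc(Oc2cc(=O)c3c(OCOC)cc(OC)c(CC=C)c3o2)cc1 | intermediate
17 | 8-allyl-5-hydroxy-7-methoxy-2-[4-(methoxymethoxy)phenoxy]-4H-chromen-4-one | COCOc1ccc(Oc2cc(=O)c3c(O)cc(OC)c(CC=C)c3o2)cc1 | intermediate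
18 | 8-allyl-5-hydroxy-2-(4-hydroxyphenoxy)-7-methoxy-4H-chromen-4-one | C=CCc1c(OC)cc(O)c2c(=O)cc(Oc3ccc(O)cc3)oc12 | intermediate
19 | 2-methyl-2-butene | CC=C(C)C | starting material
20 | 7-O-methylepimedonin G, 5-hydroxy-2-(4-hydroxyphenoxy)-7-methoxy-8-(3-methylbut-2-en-1-yl)-4H-chromen-4-one | COc1cc(O)c2c(=O)cc(Oc3ccc(O)cc3)oc2c1CC=C(C)C | target

**Totals**
Total step count: 11. Longest linear sequence: 9 steps (steps 1–6, 9, 10, 11 from compound 1); steps 7 and 8 form a two-step side branch that joins at step 9.

**Three steps most likely to fail**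

Step 4. KOt-Bu may move the allyl double bond into conjugation, ring closure may be incomplete, or the 5-O-MOM group may be lost on acidification. The fallback sets out from 6. The dianion is made with LiN(SiMe3)2 (3.2 equiv) in THF at −78 °C, treated with CS2 and then with MeI (2.2 equiv) to give the ketene dithioacetal 1-[3-allyl-2-hydroxy-4-methoxy-6-(methoxymethoxy)phenyl]-3,3-bis(methylsulfanyl)prop-2-en-1-one F1. Warming F1 with K2CO3 in DMF at 80 °C closes the ring by intramolecular conjugate addition–elimination with loss of methanethiol. The route is rejoined at 10, so 9 and step 5 are bypassed and no acidic quench is needed.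

Step 10. The unactivated 4'-O-MOM ether needs the more forcing acid, and under those conditions methanol may exchange the aryloxy group at the electrophilic C2. The fallback sets out from 12. It is coupled with a fivefold excess of hydroquinone (K2CO3, degassed DMF, rt, Ar) to give 8-allyl-2-(4-hydroxyphenoxy)-7-methoxy-5-(methoxymethoxy)-4H-chromen-4-one F2. Only the chelation-activated peri MOM ether then remains, and it falls off under much milder acid (0.5 M HCl in MeOH/THF, 0 °C → rt). The route is rejoined at 18.

Step 11. Cross-metathesis on the free diphenol may stall or leave crotyl by-product that is hard to separate from the polar product. The fallback sets out from 16. The metathesis is run on the fully protected compound (same catalyst, 19/CH2Cl2, 40 °C) to give 7-methoxy-5-(methoxymethoxy)-2-[4-(methoxymethoxy)phenoxy]-8-(3-methylbut-2-en-1-yl)-4H-chromen-4-one F3, which is easy to purify. The MOM groups are then removed with HCl in MeOH/THF at rt; the prenyl group has no ortho-OH to cyclise onto. The route is rejoined at 20.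

**Further compounds**
F1 | step 4 | 1-[3-allyl-2-hydroxy-4-methoxy-6-(methoxymethoxy)phenyl]-3,3-bis(methylsulfanyl)prop-2-en-1-one | CSC(SC)=CC(=O)c1c(O)c(CC=C)c(OC)cc1OCOC
F2 | step 10 | 8-allyl-2-(4-hydroxyphenoxy)-7-methoxy-5-(methoxymethoxy)-4H-chromen-4-one | C=CCc1c(OC)cc(OCOC)c2c(=O)cc(Oc3ccc(O)cc3)oc12
F3 | step 11 | 7-methoxy-5-(methoxymethoxy)-2-[4-(methoxymethoxy)phenoxy]-8-(3-methylbut-2-en-1-yl)-4H-chromen-4-one | COCOc1ccc(Oc2cc(=O)c3c(OCOC)cc(OC)c(CC=C(C)C)c3o2)cc1
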